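**Retrosynthetic overview**

1. Ring numbering: C1 (CHOAc), C2 (CH2), C3 (CHBr), C4 (CMe2), C5 (CHCl), C6 (=C7H–C8H2Br). The C8–Br bond and the C6=C7 geometry go back by SN2′ transposition to a C6 vinyl carbinol, then to a C6 ketone and a C6 silyloxy carbinol.
2. The strategy rests on the cis-1,3 pair C1–O / C3–Br that flanks C2 on the cyclohexane, with C3 bonded to quaternary C4. This is the retron of an aldehyde–vinyl bromo-Prins closure, so C1–C2 and C3–Br are disconnected together to acyclic aldehyde 8.
3. Aldehyde 8 is cut at C1–C6 into a formyl anion equivalent (2-lithio-1,3-dithiane) and (S)-2-chloro-3,3-dimethylpent-4-enal from catalytic enantioselective α-chlorination. The C5 chlorine centre is the only one set by a catalyst; it relays to C6, then to C1 and C3.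
4. One ring is formed, the cyclohexane, in step 5; all later steps are functional-group work at C1 and C6.

Key step: step 5

Assumption: 3,3-dimethylpent-4-enal (1) is a catalogue aldehyde and is bought.
Assumption: the (2R,5R) antipode of 2,5-diphenylpyrrolidine is taken to deliver the (S)-chloride; if the facial sense is the reverse for this substrate, the (2S,5S) catalyst is used and nothing else changes.

**Route**

Step 1
Reactants: 1 3,3-dimethylpent-4-enal; 2 N-chlorosuccinimide
Product: 3 (2S)-2-chloro-3,3-dimethylpent-4-enal
Conditions: 2 (1.2 equiv), (2R,5R)-2,5-diphenylpyrrolidine (10 mol %), CH2Cl2, 0 °C → rt; pentane, filtration through a short silica pad, solution used directly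
Reagents that add atoms: N-chlorosuccinimide (2), O=C1CCC(=O)N1Cl
Why: Enamine-catalysed electrophilic α-chlorination, in which the C2-symmetric pyrrolidine forms the E-enamine of 1 and NCS chlorinates the face left open by the phenyl groups to set the C–Cl centre (S); the flanking quaternary carbon slows re-enolisation, so the chloride should keep its configuration if used at once.

Step 2
Reactants: 3 (2S)-2-chloro-3,3-dimethylpent-4-enal; 4 1,3-dithiane
Product: 6 (1R,2S)-2-chloro-1-(1,3-dithian-2-yl)-3,3-dimethylpent-4-en-1-ol, via 2-lithio-1,3-dithiane 5 (not isolated)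
Conditions: 4, n-BuLi, THF, −30 °C; then 3, −78 °C; AcOH quench at −78 °C
Reagents that add atoms: 1,3-dithiane (4), C1CSCSC1
Why: Corey–Seebach addition of the lithiated dithiane (formyl anion equivalent) through a Cornforth-type transition state, with C–Cl anti to C=O and attack past the α-hydrogen away from the tert-alkyl group, which sets the carbinol centre (1R) anti to chlorine; the cold acidic quench prevents epoxide closure, and crystallisation of 6 is the planned point for enantiomeric upgrading.

Step 3
Reactants: 6 (1R,2S)-2-chloro-1-(1,3-dithian-2-yl)-3,3-dimethylpent-4-en-1-ol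
Product: 7 tert-butyl{[(1R,2S)-2-chloro-1-(1,3-dithian-2-yl)-3,3-dimethylpent-4-en-1-yl]oxy}dimethylsilane
Conditions: TBSOTf, 2,6-lutidine, CH2Cl2, −78 → 0 °C
Reagents that add atoms: tert-butyldimethylsilyl triflate, CC(C)(C)[Si](C)(C)OS(=O)(=O)C(F)(F)F
Why: Silylation of a hindered secondary alcohol with the silyl triflate and a pyridine base that is too weak to close the chlorohydrin to an epoxide; no stereocentre is touched.

Step 4
Reactants: 7 tert-butyl{[(1R,2S)-2-chloro-1-(1,3-dithian-2-yl)-3,3-dimethylpent-4-en-1-yl]oxy}dimethylsilane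
Product: 8 (2R,3S)-2-[(tert-butyldimethylsilyl)oxy]-3-chloro-4,4-dimethylhex-5-enal
Conditions: MeI, CaCO3, MeCN–H2O (9:1), 45 °C; used promptly
Reagents that add atoms: water, O
Why: Alkylative dithiane hydrolysis (S-methylation, opening to a thionium ion, capture by water) under buffered near-neutral conditions that spare the vinyl group, the silyl ether and the base-sensitive α-silyloxy β-chloro aldehyde.

Step 5
Reactants: 8 (2R,3S)-2-[(tert-butyldimethylsilyl)oxy]-3-chloro-4,4-dimethylhex-5-enal
Product: 9 (1S,2R,3S,5R)-5-bromo-2-[(tert-butyldimethylsilyl)oxy]-3-chloro-4,4-dimethylcyclohexan-1-ol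
Conditions: TiBr4 (1.2 equiv), 2,6-di-tert-butyl-4-methylpyridine (0.2 equiv), CH2Cl2, −78 → −40 °C; aq NaHCO3
Reagents that add atoms: titanium tetrabromide, Br[Ti](Br)(Br)Br
Why: TiBr4 binds the aldehyde oxygen of 8, the terminal vinyl carbon (C2) attacks the activated carbonyl carbon (C1), and bromide from the bromotitanate ion pair is delivered to C3 as positive charge builds there, which is the Lewis-acid halo-Prins carbocyclisation of 5-hexenals to cis-3-halocyclohexanols. The cyclohexane closes 6-endo-trig at the alkene (Markovnikov), since the 5-exo mode would need a primary cation, and no ene pathway exists because the allylic carbon C4 is quaternary, whose gem-dimethyl group also favours closure. C1 is set by a chair in which the C6 silyloxy group is equatorial (axial would be syn-axial to a C4 methyl), the cis-related C5 chlorine is therefore axial, and the titanium-bound oxygen takes the equatorial site because an axial C1–O would be syn-axial to that chlorine. C3 is set by anti addition across the alkene, bromide entering antiperiplanar to the forming C1–C2 bond, which places bromine equatorial and cis to the C1 oxygen (an axial C–Br would also be syn-axial to the chlorine). The selectivity the step needs is bromide capture ahead of a 1,2-methyl shift from C4; the contact ion pair at −78 °C and the inductive penalty that the C5 chlorine puts on the rearranged C4 cation should secure it, while the hindered pyridine keeps adventitious HBr from cleaving the silyl ether.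

Step 6
Reactants: 9 (1S,2R,3S,5R)-5-bromo-2-[(tert-butyldimethylsilyl)oxy]-3-chloro-4,4-dimethylcyclohexan-1-ol
Product: 10 (1S,2R,3S,5R)-5-bromo-2-[(tert-butyldimethylsilyl)oxy]-3-chloro-4,4-dimethylcyclohexyl acetate
Conditions: Ac2O, pyridine, DMAP (cat.), CH2Cl2, 0 °C → rt
Reagents that add atoms: acetic anhydride, CC(=O)OC(C)=O
Why: DMAP-catalysed acylation of the equatorial C1 hydroxyl; the secondary halides and the silyl ether are inert under these conditions.

Step 7
Reactants: 10 (1S,2R,3S,5R)-5-bromo-2-[(tert-butyldimethylsilyl)oxy]-3-chloro-4,4-dimethylcyclohexyl acetate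
Product: 11 (1S,2R,3S,5R)-5-bromo-3-chloro-2-hydroxy-4,4-dimethylcyclohexyl acetate
Conditions: 48% aq HF, MeCN, 0 °C → rt
Reagents that add atoms: none
Why: Acidic fluoride desilylation driven by the Si–F bond, chosen over basic fluoride to suppress 1,2-acetyl migration onto the liberated neighbouring hydroxyl.

Step 8
Reactants: 11 (1S,2R,3S,5R)-5-bromo-3-chloro-2-hydroxy-4,4-dimethylcyclohexyl acetate
Product: 12 (1S,3S,5R)-5-bromo-3-chloro-4,4-dimethyl-2-oxocyclohexyl acetate
Conditions: Dess–Martin periodinane, NaHCO3, CH2Cl2, 0 °C → rt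
Reagents that add atoms: none
Why: Dess–Martin oxidation of the secondary alcohol under buffered, non-enolising conditions; both α-centres already sit in their stable arrangement (equatorial acetate at C1, axial chlorine at C5 next to the gem-dimethyl carbon), so there is no drive to epimerise.

Step 9
Reactants: 12 (1S,3S,5R)-5-bromo-3-chloro-4,4-dimethyl-2-oxocyclohexyl acetate; 13 vinylmagnesium bromide
Product: 14 (1S,3S,5R)-5-bromo-3-chloro-2-ethenyl-2-hydroxy-4,4-dimethylcyclohexyl acetate (either C2 epimer)
Conditions: 13 (1.3 equiv), LaCl3·2LiCl (1.0 equiv), THF, −78 °C; AcOH quench at −78 °C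
Reagents that add atoms: vinylmagnesium bromide (13), C=C[Mg]Br
Why: Grignard 1,2-addition to a ketone that is activated by its α-acetoxy and α-chloro groups and by the lanthanum salt, so that it should outpace attack on the acetate and enolisation at −78 °C; the configuration of the new carbinol centre is not controlled and is erased in step 10, and the cold quench prevents acetyl transfer or epoxide closure from the alkoxide.

Step 10
Reactants: 14 (1S,3S,5R)-5-bromo-3-chloro-2-ethenyl-2-hydroxy-4,4-dimethylcyclohexyl acetate
Product: 15 (1S,2Z,3R,5R)-5-bromo-2-(2-bromoethylidene)-3-chloro-4,4-dimethylcyclohexyl acetate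
Conditions: PBr3 (0.4 equiv), pyridine (cat.), Et2O, −20 → 0 °C
Reagents that add atoms: phosphorus tribromide, BrP(Br)Br
Why: SN2′ displacement of the tertiary allylic bromophosphite by bromide at the unhindered vinyl terminus (allylic transposition of a tertiary vinyl carbinol to a primary allylic bromide), ionisation being disfavoured by the flanking C–OAc and C–Cl bonds; allylic 1,3-strain with the equatorial C1 acetate steers C8 to the C5 side, where the in-plane position carries only hydrogen, so the Z isomer is expected both kinetically and after bromide-mediated equilibration.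

**Compound list**

1 | 3,3-dimethylpent-4-enal | C=CC(C)(C)CC=O | starting material
2 | N-chlorosuccinimide | O=C1CCC(=O)N1Cl | starting material
3 | (2S)-2-chloro-3,3-dimethylpent-4-enal | O=C[C@@H](Cl)C(C)(C)C=C | intermediate
4 | 1,3-dithiane | C1CSCSC1 | starting material
5 | 2-lithio-1,3-dithiane | [Li]C1SCCCS1 | intermediate
6 | (1R,2S)-2-chloro-1-(1,3-dithian-2-yl)-3,3-dimethylpent-4-en-1-ol | O[C@H](C1SCCCS1)[C@@H](Cl)C(C)(C)C=C | intermediate
7 | tert-butyl{[(1R,2S)-2-chloro-1-(1,3-dithian-2-yl)-3,3-dimethylpent-4-en-1-yl]oxy}dimethylsilane | CC(C)(C)[Si](C)(C)O[C@H](C1SCCCS1)[C@@H](Cl)C(C)(C)C=C | intermediate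
8 | (2R,3S)-2-[(tert-butyldimethylsilyl)oxy]-3-chloro-4,4-dimethylhex-5-enal | O=C[C@@H](O[Si](C)(C)C(C)(C)C)[C@@H](Cl)C(C)(C)C=C | intermediate
9 | (1S,2R,3S,5R)-5-bromo-2-[(tert-butyldimethylsilyl)oxy]-3-chloro-4,4-dimethylcyclohexan-1-ol (OH, Br, OSi equatorial; Cl axial) | O[C@H]1C[C@@H](Br)C(C)(C)[C@H](Cl)[C@@H]1O[Si](C)(C)C(C)(C)C | intermediate
10 | (1S,2R,3S,5R)-5-bromo-2-[(tert-butyldimethylsilyl)oxy]-3-chloro-4,4-dimethylcyclohexyl acetate | CC(=O)O[C@H]1C[C@@H](Br)C(C)(C)[C@H](Cl)[C@@H]1O[Si](C)(C)C(C)(C)C | intermediate
11 | (1S,2R,3S,5R)-5-bromo-3-chloro-2-hydroxy-4,4-dimethylcyclohexyl acetate | CC(=O)O[C@H]1C[C@@H](Br)C(C)(C)[C@H](Cl)[C@@H]1O | intermediate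
12 | (1S,3S,5R)-5-bromo-3-chloro-4,4-dimethyl-2-oxocyclohexyl acetate | CC(=O)O[C@H]1C[C@@H](Br)C(C)(C)[C@H](Cl)C1=O | intermediate
13 | vinylmagnesium bromide | C=C[Mg]Br | starting material
14 | (1S,3S,5R)-5-bromo-3-chloro-2-ethenyl-2-hydroxy-4,4-dimethylcyclohexyl acetate (carbinol centre C2 uncontrolled, either epimer) | CC(=O)O[C@H]1C[C@@H](Br)C(C)(C)[C@H](Cl)C1(O)C=C | intermediate
15 | (1S,2Z,3R,5R)-5-bromo-2-(2-bromoethylidene)-3-chloro-4,4-dimethylcyclohexyl acetate | CC(=O)O[C@H]1C[C@@H](Br)C(C)(C)[C@H](Cl)/C1=C\CBr | target

**Totals**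

Total step count: 10. Longest linear sequence: 10 steps (1 → 15).

**Steps most likely to fail**

Step 5. The secondary cation that develops at C3 sits next to quaternary C4 and may undergo a Wagner–Meerwein methyl shift or lose a proton before bromide arrives; the Lewis acid may also cleave the silyl ether. The fallback sets out from 8 and comes back at 10. It makes the C1–C2 bond by enolate addition and the C–Br bond by SN2 inversion, so no cation is formed at C3.
- Tsuji–Wacker oxidation of the vinyl group of 8 (PdCl2, CuCl, O2, DMF–H2O) should give the keto aldehyde (2R,3S)-2-[(tert-butyldimethylsilyl)oxy]-3-chloro-4,4-dimethyl-5-oxohexanal F1.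
- Boron enolisation of its methyl ketone, the only enolisable ketone position (c-Hex2BCl, Et3N, Et2O, −78 → 0 °C), and intramolecular aldol addition should close the ring to the β-hydroxy ketone (3S,4R,5S)-4-[(tert-butyldimethylsilyl)oxy]-3-chloro-5-hydroxy-2,2-dimethylcyclohexan-1-one F2. The same chair preferences place the new hydroxyl equatorial.
- L-Selectride (THF, −78 °C) should attack the ketone from the equatorial side, the axial side being screened by the syn-axial chlorine, to give the axial alcohol (1S,3S,5S,6R)-6-[(tert-butyldimethylsilyl)oxy]-5-chloro-4,4-dimethylcyclohexane-1,3-diol F3.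
- Selective acetylation of the less hindered equatorial hydroxyl (Ac2O, pyridine, 0 °C) should give the monoacetate (1S,2R,3S,5S)-2-[(tert-butyldimethylsilyl)oxy]-3-chloro-5-hydroxy-4,4-dimethylcyclohexyl acetate F4.
- An Appel reaction (CBr4, PPh3, toluene, 60 °C) with inversion at the neopentyl-type carbinol would then deliver the equatorial bromide 10.

Step 10. The tertiary allylic bromophosphite may ionise and lose a proton to a diene, the neighbouring acetate may participate, and the SN2′ event may not discriminate the two alkene geometries. The fallback sets out from 14 and comes back at 15.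
- Rhenium-oxo-catalysed 1,3-transposition of the allylic alcohol (Ph3SiOReO3, Et2O, −50 → 0 °C) should move the hydroxyl to the primary terminus under thermodynamic control, giving (1S,2Z,3R,5R)-5-bromo-3-chloro-2-(2-hydroxyethylidene)-4,4-dimethylcyclohexyl acetate F5. Any E isomer can be removed at this alcohol stage.
- An Appel reaction (CBr4, PPh3, CH2Cl2, 0 °C) then converts the primary allylic alcohol into 15 without touching the alkene geometry.

Step 9. The Grignard reagent may attack the acetate carbonyl or enolise the ketone, and the new alkoxide may take up the acetyl group or displace the neighbouring chloride. The fallback sets out from 12 and comes back at 14.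
- Ethynylmagnesium bromide (THF, −40 → 0 °C), an sp nucleophile that is much less basic and much slower towards esters, should give the ethynyl carbinol (1S,3S,5R)-5-bromo-3-chloro-2-ethynyl-2-hydroxy-4,4-dimethylcyclohexyl acetate F6.
- Semi-hydrogenation over Lindlar catalyst (H2, quinoline, EtOAc) then gives 14, the alkyl halides being inert to these conditions.

**Further compounds**

F1 | step 5 | (2R,3S)-2-[(tert-butyldimethylsilyl)oxy]-3-chloro-4,4-dimethyl-5-oxohexanal | O=C[C@@H](O[Si](C)(C)C(C)(C)C)[C@@H](Cl)C(C)(C)C(C)=O
F2 | step 5 | (3S,4R,5S)-4-[(tert-butyldimethylsilyl)oxy]-3-chloro-5-hydroxy-2,2-dimethylcyclohexan-1-one | O[C@H]1CC(=O)C(C)(C)[C@H](Cl)[C@@H]1O[Si](C)(C)C(C)(C)C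
F3 | step 5 | (1S,3S,5S,6R)-6-[(tert-butyldimethylsilyl)oxy]-5-chloro-4,4-dimethylcyclohexane-1,3-diol | O[C@H]1C[C@H](O)C(C)(C)[C@H](Cl)[C@@H]1O[Si](C)(C)C(C)(C)C
F4 | step 5 | (1S,2R,3S,5S)-2-[(tert-butyldimethylsilyl)oxy]-3-chloro-5-hydroxy-4,4-dimethylcyclohexyl acetate | CC(=O)O[C@H]1C[C@H](O)C(C)(C)[C@H](Cl)[C@@H]1O[Si](C)(C)C(C)(C)C
F5 | step 10 | (1S,2Z,3R,5R)-5-bromo-3-chloro-2-(2-hydroxyethylidene)-4,4-dimethylcyclohexyl acetate | CC(=O)O[C@H]1C[C@@H](Br)C(C)(C)[C@H](Cl)/C1=C\CO
F6 | step 9 | (1S,3S,5R)-5-bromo-3-chloro-2-ethynyl-2-hydroxy-4,4-dimethylcyclohexyl acetate (either C2 epimer) | CC(=O)O[C@H]1C[C@@H](Br)C(C)(C)[C@H](Cl)C1(O)C#C
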